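At early times this flask is a stirred suspension: solid G passes into solution as Q, while a little catalyst L turns Q into D and two L at a time are lost to L2.

G 0.083 M; L 0.61 mol%; time 12 min

1. how much D there is at 12 min, in percent of the G charged
2. how much Q there is at 12 min, in percent of the G charged

- a step written with two of one species runs at k times the square of its concentration and takes two of it each time
- as a solid, counted per litre of solution: G
- at the start none of G is in solution
- what has only dissolved of G counts as not reacted
- Q means what is dissolved; the solid is not counted in it
- run time (flask): 12 min

    Q + L ⇌ D + L, rate k1*[Q]*[L] forward; the back reaction follows from the equilibrium constant (K1 = 0.15, k1 = 71 M⁻¹ s⁻¹)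
    D + L ⇌ Z + L, rate k2*[L]*[D] forward; the back reaction follows from the equilibrium constant (K2 = 1.1, k2 = 7.7 M⁻¹ s⁻¹)
    Z + L ⇌ Q + L, rate k3*[L]*[Z] forward; the back reaction follows from the equilibrium constant (k3 = 24 M⁻¹ s⁻¹)
    G ⇌ Q, rate k4*(cs4 - [Q]) while solid is left; crystals form when [Q] > cs4 (cs4 = 29 mM, k4 = 0.020 s⁻¹)
    2 L → L2 (k5 = 100 M⁻¹ s⁻¹)
    D ⇌ J (K6 = 0.10, k6 = 0.057 s⁻¹)

I begin with the solubility 29 mM over the charge 0.083 M, which gives 34.9%. I call this the saturation share, the percent of the charged G that Q can hold as long as solid is present. The half-life of dissolution, 0.578 min, is short against the 12 min of the run, so I expect Q to reach that share if solid lasts. Even with D, Z and J all at equilibrium with saturated Q, the dissolved forms come to 46.5% of the charge, which is less than the whole charge, so I expect solid to last. By the forward rate of step 1 alone, at the charged catalyst, Q has a half-life of 0.32 min, short against the run, so I put D at 0.15 times the share, 5.24%. L falls meanwhile, so I hold this second figure less firmly.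

The forecast gives 34.9% of Q and 5.2% of D, reasoning that “Q sits just under its 29 mM solubility”.

The simulation gives 34.9% of Q and 5.10% of D at 12.0 min.

In this flask Q stands at the saturation share of 34.9%, with 57.6% of the charge still solid G at 12.0 min. Half of the dissolution up to that time is done by 0.730 min, far sooner than the end of the run, and at 0.730 min Q is being made 6.89 times as fast as it is used up, each step taken net. In the neighbouring flask with 0.050 M of G, the saturation share is 58.0%, and that flask holds 57.9% of Q at 12.0 min.

(All constants come from no measurement; no experiment stands behind them.)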